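**Plan**
Numbering (germacrane): ring C1–C10 with C1=C10 (C14 on C10), C9–O, C7 bearing C11(=C13)–C12, and the C4–C5 epoxide (C15 on C4). The ten-membered ring is cut at C1–C2: C1 is the β-carbon of a 2-(oxymethyl)allylic alcohol unit (C9–C10(C14)=C1, a β-iodo Morita–Baylis–Hillman retron) and C2 is a primary carbon two atoms from the C4=C5 olefin, so the seco compound is a (Z)-alkenyl iodide/primary alkylboron pair.
Further cuts: C9–C10 (asymmetric iodo-aldol with methyl propiolate, which also brings C1 and C14), C2–C3 (Ireland–Claisen [3,3] rearrangement that fixes the C4=C5 geometry; its carboxyl carbon is then exchanged for boron) and C4–C5 (2-lithioallyl ether plus aldehyde).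
Chiral pool: (R)-carvone with C2 and its methyl excised supplies C5–C9 and the isopropenyl unit (carvone C3, C4, C5, C6, C1 become C5, C6, C7, C8, C9; carvone C10 becomes C12).
Forward order: carvone → C12–O → ring cleavage → western chain → boron at C2 → iodo-enoate → ten-membered carbocycle by palladium-catalysed C1–C2 coupling → esters at C14, C9, C12 → oxirane ring last.
Stereochemistry: C7 from carvone; C9 from the oxazaborolidinium catalyst; C1=C10 from the (Z)-iodide (retention) and C4=C5 from the Claisen chair; C4/C5 from L-(+)-tartrate (Sharpless); C2'/C3' of the side chain from an Evans syn-aldol.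

Key step: step 13

Assumption: the oxazaborolidinium ion is taken to expose one face of the bound aldehyde (boron-coordinated carbonyl with a formyl C–H···O contact), with the si face required in step 12 chosen by the catalyst enantiomer.

Step 1
Reactants: 1 (R)-carvone
Product: 2 (5R)-5-(3-hydroxyprop-1-en-2-yl)-2-methylcyclohex-2-en-1-one
Conditions: SeO2 (cat.), tBuOOH, CH2Cl2, rt
Reagents that add atoms: selenium dioxide O=[Se]=O (oxygen carrier); tert-butyl hydroperoxide CC(C)(C)OO (terminal oxidant)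
Why: Riley-type allylic hydroxylation (ene reaction then [2,3]-sigmatropic shift) should take place at the electron-rich 1,1-disubstituted olefin and not at the deactivated enone, removing hydrogen from the methyl group in preference to the ring methine, and it leaves C5 of carvone (the future C7) untouched.

Step 2
Reactants: 2 (5R)-5-(3-hydroxyprop-1-en-2-yl)-2-methylcyclohex-2-en-1-one
Product: 3 (5R)-2-methyl-5-[3-(naphthalen-2-ylmethoxy)prop-1-en-2-yl]cyclohex-2-en-1-one
Conditions: 2-(bromomethyl)naphthalene, Ag2O, 4 Å molecular sieves, CH2Cl2, rt, dark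
Reagents that add atoms: 2-(bromomethyl)naphthalene BrCc1ccc2ccccc2c1
Why: Ag2O-promoted Williamson-type etherification under near-neutral conditions should protect the primary allylic alcohol without enolizing the enone, and the 2-naphthylmethyl ether should withstand the acids, bases, hydrides and Lewis acids used up to step 19 before its oxidative removal in step 20.

Step 3
Reactants: 3 (5R)-2-methyl-5-[3-(naphthalen-2-ylmethoxy)prop-1-en-2-yl]cyclohex-2-en-1-one
Product: 4 (1R,4R,6R)-1-methyl-4-[3-(naphthalen-2-ylmethoxy)prop-1-en-2-yl]-7-oxabicyclo[4.1.0]heptan-2-one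
Conditions: 30% H2O2, NaOH (cat.), MeOH, 0 °C
Reagents that add atoms: hydrogen peroxide OO
Why: Weitz–Scheffer nucleophilic epoxidation should attack only the enone olefin, anti to the ring substituent, and the two new stereocentres are destroyed in step 4.

Step 4
Reactants: 4 (1R,4R,6R)-1-methyl-4-[3-(naphthalen-2-ylmethoxy)prop-1-en-2-yl]-7-oxabicyclo[4.1.0]heptan-2-one
Product: 6 (3R)-3-[3-(naphthalen-2-ylmethoxy)prop-1-en-2-yl]-5-oxopentanoic acid, via trans-diol 5 (not isolated)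
Conditions: 1 M H2SO4, THF, rt; then NaIO4, THF/H2O, pH 4–5, 0 °C → rt
Reagents that add atoms: water O; sodium periodate [Na+].[O-]I(=O)(=O)=O
Why: acid-mediated hydration of the epoxide at the β-carbon followed by Malaprade-type periodate cleavage of the glycol and of the resulting α-dicarbonyl should excise carvone C2 with its methyl as acetic acid, leaving carvone C3 as the aldehyde (future C5) and C1 as the acid (future C9) without touching the stereocentre.

Step 5
Reactants: 6 (3R)-3-[3-(naphthalen-2-ylmethoxy)prop-1-en-2-yl]-5-oxopentanoic acid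
Product: 7 methyl (3R)-3-[3-(naphthalen-2-ylmethoxy)prop-1-en-2-yl]-5-oxopentanoate
Conditions: Me3SiCHN2, toluene/MeOH, 0 °C
Reagents that add atoms: (trimethylsilyl)diazomethane C[Si](C)(C)C=[N+]=[N-]
Why: methyl ester formation with the diazoalkane is selective for the carboxylic acid (it also drains the hydroxy-lactone tautomer through the open form) and leaves the aldehyde free.

Step 6
Reactants: 8 2-bromoprop-2-en-1-ol
Product: 9 [(2-bromoprop-2-en-1-yl)oxy](tert-butyl)diphenylsilane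
Conditions: tBuPh2SiCl, imidazole, CH2Cl2, rt
Reagents that add atoms: tert-butyl(chloro)diphenylsilane CC(C)(C)[Si](Cl)(c1ccccc1)c1ccccc1
Why: standard silylation gives a C15–O protecting group that should survive tBuLi, enolate, hydride, Lewis-acid and palladium steps and is removed only in step 21.

Step 7
Reactants: 9 [(2-bromoprop-2-en-1-yl)oxy](tert-butyl)diphenylsilane, 7 methyl (3R)-3-[3-(naphthalen-2-ylmethoxy)prop-1-en-2-yl]-5-oxopentanoate
Product: 12 methyl (3R)-5-(acetyloxy)-6-{[(tert-butyldiphenylsilyl)oxy]methyl}-3-[3-(naphthalen-2-ylmethoxy)prop-1-en-2-yl]hept-6-enoate (C5 epimers), via vinyllithium 10 (not isolated), via lithium alkoxide 11 (not isolated)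
Conditions: 9, tBuLi (2 equiv), Et2O, −78 °C; add 7, −78 °C; then Ac2O, −78 °C → rt
Reagents that add atoms: acetic anhydride CC(=O)OC(C)=O
Why: bromine–lithium exchange gives a 2-lithioallyl ether whose 1,2-addition to the aldehyde is faster than attack on the methyl ester at −78 °C, in situ O-acetylation pre-empts δ-lactone formation, and the new carbinol centre (C5) is formed as an epimer mixture of no consequence because it becomes sp2 in step 8.

Step 8
Reactants: 12 methyl (3R)-5-(acetyloxy)-6-{[(tert-butyldiphenylsilyl)oxy]methyl}-3-[3-(naphthalen-2-ylmethoxy)prop-1-en-2-yl]hept-6-enoate (C5 epimers)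
Product: 15 (4Z,7R)-4-{[(tert-butyldiphenylsilyl)oxy]methyl}-9-methoxy-7-[3-(naphthalen-2-ylmethoxy)prop-1-en-2-yl]-9-oxonon-4-enoic acid, via bis(silyl ketene acetal) 13 (not isolated), via trimethylsilyl ester 14 (not isolated)
Conditions: LiN(iPr)2 (2.5 equiv), Me3SiCl, THF, −78 °C → 50 °C; then 1 M HCl
Reagents that add atoms: none
Why: Ireland–Claisen rearrangement through a chair transition state with the C6 chain equatorial on the carbinol carbon should form C2–C3 and deliver the trisubstituted C4=C5 olefin with C6 trans to C3 and cis to the silyloxymethyl carbon from either C5 epimer, while the methyl ester is regenerated from its ketene acetal on work-up.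

Step 9
Reactants: 15 (4Z,7R)-4-{[(tert-butyldiphenylsilyl)oxy]methyl}-9-methoxy-7-[3-(naphthalen-2-ylmethoxy)prop-1-en-2-yl]-9-oxonon-4-enoic acid
Product: 16 1-(1,3-dioxoisoindolin-2-yl) 9-methyl (4Z,7R)-4-{[(tert-butyldiphenylsilyl)oxy]methyl}-7-[3-(naphthalen-2-ylmethoxy)prop-1-en-2-yl]non-4-enedioate
Conditions: N-hydroxyphthalimide, N,N'-diisopropylcarbodiimide, DMAP (cat.), CH2Cl2, rt
Reagents that add atoms: N-hydroxyphthalimide O=C1c2ccccc2C(=O)N1O
Why: carbodiimide coupling (Steglich type) gives the redox-active N-(acyloxy)phthalimide needed for radical decarboxylation.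

Step 10
Reactants: 16 1-(1,3-dioxoisoindolin-2-yl) 9-methyl (4Z,7R)-4-{[(tert-butyldiphenylsilyl)oxy]methyl}-7-[3-(naphthalen-2-ylmethoxy)prop-1-en-2-yl]non-4-enedioate
Product: 18 methyl (3R,5Z)-6-{[(tert-butyldiphenylsilyl)oxy]methyl}-3-[3-(naphthalen-2-ylmethoxy)prop-1-en-2-yl]-8-(4,4,5,5-tetramethyl-1,3,2-dioxaborolan-2-yl)oct-5-enoate, via catechol boronate 17 (not isolated)
Conditions: bis(catecholato)diboron, N,N-dimethylacetamide, blue LEDs (450 nm), rt; then pinacol, Et3N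
Reagents that add atoms: bis(catecholato)diboron B1(Oc2ccccc2O1)B1Oc2ccccc2O1; pinacol CC(C)(O)C(C)(C)O
Why: photochemical decarboxylative borylation (the ester–diboron–amide complex fragments under blue light to the primary C2 radical, which is borylated, then transesterified with pinacol) puts boron on C2 without any hydroboration, so none of the three olefins is at risk.

Step 11
Reactants: 18 methyl (3R,5Z)-6-{[(tert-butyldiphenylsilyl)oxy]methyl}-3-[3-(naphthalen-2-ylmethoxy)prop-1-en-2-yl]-8-(4,4,5,5-tetramethyl-1,3,2-dioxaborolan-2-yl)oct-5-enoate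
Product: 19 (3R,5Z)-6-{[(tert-butyldiphenylsilyl)oxy]methyl}-3-[3-(naphthalen-2-ylmethoxy)prop-1-en-2-yl]-8-(4,4,5,5-tetramethyl-1,3,2-dioxaborolan-2-yl)oct-5-enal
Conditions: iBu2AlH (1.1 equiv), CH2Cl2, −78 °C; aq. potassium sodium tartrate
Reagents that add atoms: none
Why: partial reduction of the only ester by iBu2AlH at −78 °C through a stable tetrahedral aluminium hemiacetal should give the C9 aldehyde, with the pinacol boronate and both ethers inert to the hydride.

Step 12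
Reactants: 19 (3R,5Z)-6-{[(tert-butyldiphenylsilyl)oxy]methyl}-3-[3-(naphthalen-2-ylmethoxy)prop-1-en-2-yl]-8-(4,4,5,5-tetramethyl-1,3,2-dioxaborolan-2-yl)oct-5-enal, 20 methyl prop-2-ynoate
Product: 23 methyl (2Z,3R,5R,7Z)-8-{[(tert-butyldiphenylsilyl)oxy]methyl}-3-hydroxy-2-(iodomethylidene)-5-[3-(naphthalen-2-ylmethoxy)prop-1-en-2-yl]-10-(4,4,5,5-tetramethyl-1,3,2-dioxaborolan-2-yl)dec-7-enoate, via silyl iodoallenoate 21 (not isolated), via trimethylsilyl ether 22 (not isolated)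
Conditions: Me3SiI, o-tolyl-oxazaborolidinium triflimide (20 mol%, from α,α-diphenylprolinol of the enantiomeric series that furnishes 23), CH2Cl2, −78 °C; then 1 M HCl, THF
Reagents that add atoms: iodotrimethylsilane C[Si](C)(C)I
Why: in this three-component iodo-aldol (β-iodo Morita–Baylis–Hillman) coupling Me3SiI adds to the propiolate to give the silyl β-iodoallenoate, which adds to the catalyst-bound aldehyde on its exposed si face so that C9 should be set (R) under catalyst control, and the kinetic addition geometry should give the (Z)-vinyl iodide with iodine cis to the ester.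

Step 13
Reactants: 23 methyl (2Z,3R,5R,7Z)-8-{[(tert-butyldiphenylsilyl)oxy]methyl}-3-hydroxy-2-(iodomethylidene)-5-[3-(naphthalen-2-ylmethoxy)prop-1-en-2-yl]-10-(4,4,5,5-tetramethyl-1,3,2-dioxaborolan-2-yl)dec-7-enoate
Product: 25 methyl (1Z,5Z,8R,10R)-5-{[(tert-butyldiphenylsilyl)oxy]methyl}-10-hydroxy-8-[3-(naphthalen-2-ylmethoxy)prop-1-en-2-yl]cyclodeca-1,5-diene-1-carboxylate, via potassium trifluoroborate 24 (not isolated)
Conditions: KHF2 (aq), MeOH, rt, then evaporation; [1,1'-bis(diphenylphosphino)ferrocene]dichloropalladium (PdCl2(dppf)·CH2Cl2, 15 mol%), Cs2CO3, THF/H2O (10:1), 65 °C, slow addition to 0.002 M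
Reagents that add atoms: none
Why: zerovalent palladium inserts into the C1–I bond of the (Z)-β-iodoenoate with retention, the primary C2 alkyl group is transferred from boron (trifluoroborate hydrolysed in situ) under base, and C(sp2)–C(sp3) reductive elimination from an eleven-membered alkyl(alkenyl) divalent palladium intermediate forms C1–C2. The closest known reaction type is the B-alkyl Suzuki–Miyaura macrocyclization, combined with the alkyltrifluoroborate/alkenyl halide coupling. The ring closed is the ten-membered carbocycle C1–C10, closed endo with respect to the C1=C10 olefin (both olefin carbons end up in the ring). No stereocentre is formed; the C1=C10 geometry (C2 cis to C14, trans across the ring) is fixed by the preformed (Z)-iodide because both organometallic steps are stereoretentive, and C4=C5 was fixed in step 8. The step needs chemoselective activation of the alkenyl iodide, which is secured by having only silyl and naphthylmethyl allylic ethers present (they do not ionize to π-allyl species, which is why the allylic esters are introduced afterwards), and cyclization over oligomerization, which is secured by high dilution and by the two trisubstituted olefins and the C7 branch that restrict the tether; 65 °C should keep the product below the onset of Cope rearrangement to an elemane.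

Step 14
Reactants: 25 methyl (1Z,5Z,8R,10R)-5-{[(tert-butyldiphenylsilyl)oxy]methyl}-10-hydroxy-8-[3-(naphthalen-2-ylmethoxy)prop-1-en-2-yl]cyclodeca-1,5-diene-1-carboxylate
Product: 26 (1R,2E,6Z,9R)-6-{[(tert-butyldiphenylsilyl)oxy]methyl}-2-(hydroxymethyl)-9-[3-(naphthalen-2-ylmethoxy)prop-1-en-2-yl]cyclodeca-2,6-dien-1-ol
Conditions: iBu2AlH (4 equiv), CH2Cl2, −78 → −40 °C; aq. potassium sodium tartrate
Reagents that add atoms: none
Why: 1,2-reduction of the conjugated methyl ester, the only ester present at this stage, should give the C14 allylic alcohol without touching the olefins.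

Step 15
Reactants: 27 (4R)-4-benzyl-3-propanoyl-1,3-oxazolidin-2-one
Product: 30 (4R)-4-benzyl-3-[(2R,3S)-3-hydroxy-2-methylbutanoyl]-1,3-oxazolidin-2-one, via boron enolate 28 (not isolated), via boron aldolate 29 (not isolated)
Conditions: Bu2BOTf, iPr2NEt, CH2Cl2, −78 → 0 °C; CH3CHO, −78 → 0 °C; then pH 7 buffer, MeOH, H2O2
Reagents that add atoms: acetaldehyde CC=O
Why: in the Evans syn-aldol the (Z)-boron enolate reacts through a closed chair transition state on the face away from the benzyl group, so the (R)-auxiliary should give the (2R,3S) syn adduct.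

Step 16
Reactants: 30 (4R)-4-benzyl-3-[(2R,3S)-3-hydroxy-2-methylbutanoyl]-1,3-oxazolidin-2-one
Product: 31 (4R)-4-benzyl-3-[(2R,3S)-3-{[tert-butyl(dimethyl)silyl]oxy}-2-methylbutanoyl]-1,3-oxazolidin-2-one
Conditions: tBuMe2SiOTf, 2,6-lutidine, CH2Cl2, 0 °C
Reagents that add atoms: tert-butyldimethylsilyl triflate CC(C)(C)[Si](C)(C)OS(=O)(=O)C(F)(F)F
Why: silylation of the secondary alcohol under non-nucleophilic conditions prevents retro-aldol cleavage and self-acylation of the hydroxy acid in step 18.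

Step 17
Reactants: 31 (4R)-4-benzyl-3-[(2R,3S)-3-{[tert-butyl(dimethyl)silyl]oxy}-2-methylbutanoyl]-1,3-oxazolidin-2-one
Product: 33 (2R,3S)-3-{[tert-butyl(dimethyl)silyl]oxy}-2-methylbutanoic acid, via lithium peroxycarboxylate 32 (not isolated)
Conditions: LiOH, H2O2, THF/H2O, 0 °C; then Na2SO3; then 1 M HCl
Reagents that add atoms: hydrogen peroxide OO
Why: hydroperoxide attacks the exocyclic imide carbonyl selectively, so the auxiliary is released and the acid is obtained after sulfite reduction without epimerization at C2.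

Step 18
Reactants: 26 (1R,2E,6Z,9R)-6-{[(tert-butyldiphenylsilyl)oxy]methyl}-2-(hydroxymethyl)-9-[3-(naphthalen-2-ylmethoxy)prop-1-en-2-yl]cyclodeca-2,6-dien-1-ol, 33 (2R,3S)-3-{[tert-butyl(dimethyl)silyl]oxy}-2-methylbutanoic acid
Product: 34 [(1E,5Z,8R,10R)-5-{[(tert-butyldiphenylsilyl)oxy]methyl}-10-hydroxy-8-[3-(naphthalen-2-ylmethoxy)prop-1-en-2-yl]cyclodeca-1,5-dien-1-yl]methyl (2R,3S)-3-{[tert-butyl(dimethyl)silyl]oxy}-2-methylbutanoate
Conditions: EDC·HCl, DMAP (cat.), CH2Cl2, −20 → 0 °C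
Reagents that add atoms: none
Why: Steglich-type esterification at low temperature should acylate the unhindered primary allylic C14 hydroxyl in preference to the secondary C9 hydroxyl, which sits next to the fully substituted olefin carbon.

Step 19
Reactants: 34 [(1E,5Z,8R,10R)-5-{[(tert-butyldiphenylsilyl)oxy]methyl}-10-hydroxy-8-[3-(naphthalen-2-ylmethoxy)prop-1-en-2-yl]cyclodeca-1,5-dien-1-yl]methyl (2R,3S)-3-{[tert-butyl(dimethyl)silyl]oxy}-2-methylbutanoate, 35 3-methylbut-2-enoic acid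
Product: 36 (1R,2E,6Z,9R)-2-({[(2R,3S)-3-{[tert-butyl(dimethyl)silyl]oxy}-2-methylbutanoyl]oxy}methyl)-6-{[(tert-butyldiphenylsilyl)oxy]methyl}-9-[3-(naphthalen-2-ylmethoxy)prop-1-en-2-yl]cyclodeca-2,6-dien-1-yl 3-methylbut-2-enoate
Conditions: N,N'-diisopropylcarbodiimide, DMAP, CH2Cl2, 0 °C → rt
Reagents that add atoms: none
Why: Steglich esterification of the remaining secondary allylic alcohol with the free acid avoids the ketene pathway by which the acid chloride deconjugates, and C9 is not touched at carbon so its configuration is retained.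

Step 20
Reactants: 36 (1R,2E,6Z,9R)-2-({[(2R,3S)-3-{[tert-butyl(dimethyl)silyl]oxy}-2-methylbutanoyl]oxy}methyl)-6-{[(tert-butyldiphenylsilyl)oxy]methyl}-9-[3-(naphthalen-2-ylmethoxy)prop-1-en-2-yl]cyclodeca-2,6-dien-1-yl 3-methylbut-2-enoate
Product: 38 (1R,2E,6Z,9R)-9-[3-(acetyloxy)prop-1-en-2-yl]-2-({[(2R,3S)-3-{[tert-butyl(dimethyl)silyl]oxy}-2-methylbutanoyl]oxy}methyl)-6-{[(tert-butyldiphenylsilyl)oxy]methyl}cyclodeca-2,6-dien-1-yl 3-methylbut-2-enoate, via C12 alcohol 37 (not isolated)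
Conditions: DDQ, CH2Cl2/pH 7 phosphate buffer, 0 °C → rt; aqueous work-up; then Ac2O, pyridine, DMAP (cat.), CH2Cl2, 0 °C
Reagents that add atoms: acetic anhydride CC(=O)OC(C)=O
Why: DDQ removes the electron-rich naphthylmethyl ether by hydride abstraction and hydrolysis of the oxocarbenium ion while silyl ethers, esters and olefins stay intact, and acetylation then installs the C12 acetate that could not have been carried through the hydride and palladium steps.

Step 21
Reactants: 38 (1R,2E,6Z,9R)-9-[3-(acetyloxy)prop-1-en-2-yl]-2-({[(2R,3S)-3-{[tert-butyl(dimethyl)silyl]oxy}-2-methylbutanoyl]oxy}methyl)-6-{[(tert-butyldiphenylsilyl)oxy]methyl}cyclodeca-2,6-dien-1-yl 3-methylbut-2-enoate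
Product: 39 (1R,2E,6Z,9R)-9-[3-(acetyloxy)prop-1-en-2-yl]-6-(hydroxymethyl)-2-({[(2R,3S)-3-hydroxy-2-methylbutanoyl]oxy}methyl)cyclodeca-2,6-dien-1-yl 3-methylbut-2-enoate
Conditions: HF·pyridine, excess pyridine, THF, 0 °C → rt
Reagents that add atoms: none
Why: pyridine-buffered fluoride desilylation should remove both silyl ethers without acyl migration and without acid-induced transannular cyclization of the 1,5-diene.

Step 22
Reactants: 39 (1R,2E,6Z,9R)-9-[3-(acetyloxy)prop-1-en-2-yl]-6-(hydroxymethyl)-2-({[(2R,3S)-3-hydroxy-2-methylbutanoyl]oxy}methyl)cyclodeca-2,6-dien-1-yl 3-methylbut-2-enoate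
Product: 40 CNP0227102.1
Conditions: Ti(OiPr)4 (30 mol%), L-(+)-diethyl tartrate (36 mol%), tBuOOH (anhydrous), 4 Å molecular sieves, CH2Cl2, −20 °C
Reagents that add atoms: tert-butyl hydroperoxide CC(C)(C)OO
Why: in this Sharpless asymmetric epoxidation only C4=C5 carries a free allylic hydroxyl (C15–OH), so the titanium tartrate complex should epoxidize it chemoselectively, and L-(+)-tartrate delivers oxygen to the face that gives the (4S,5R) trans-epoxide (the same face, relative to the carbinol carbon, as in the geraniol to (2S,3S)-epoxygeraniol case).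

**Compound list**
1 | (R)-carvone, (5R)-2-methyl-5-(prop-1-en-2-yl)cyclohex-2-en-1-one | C=C(C)[C@@H]1CC=C(C)C(=O)C1 | starting material
2 | (5R)-5-(3-hydroxyprop-1-en-2-yl)-2-methylcyclohex-2-en-1-one | C=C(CO)[C@@H]1CC=C(C)C(=O)C1 | intermediate
3 | (5R)-2-methyl-5-[3-(naphthalen-2-ylmethoxy)prop-1-en-2-yl]cyclohex-2-en-1-one | C=C(COCc1ccc2ccccc2c1)[C@@H]1CC=C(C)C(=O)C1 | intermediate
4 | (1R,4R,6R)-1-methyl-4-[3-(naphthalen-2-ylmethoxy)prop-1-en-2-yl]-7-oxabicyclo[4.1.0]heptan-2-one | C=C(COCc1ccc2ccccc2c1)[C@@H]1C[C@H]2O[C@@]2(C)C(=O)C1 | intermediate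
5 | (2R,3S,5R)-2,3-dihydroxy-2-methyl-5-[3-(naphthalen-2-ylmethoxy)prop-1-en-2-yl]cyclohexan-1-one | C=C(COCc1ccc2ccccc2c1)[C@@H]1C[C@H](O)[C@@](C)(O)C(=O)C1 | intermediate
6 | (3R)-3-[3-(naphthalen-2-ylmethoxy)prop-1-en-2-yl]-5-oxopentanoic acid | C=C(COCc1ccc2ccccc2c1)[C@H](CC=O)CC(=O)O | intermediate
7 | methyl (3R)-3-[3-(naphthalen-2-ylmethoxy)prop-1-en-2-yl]-5-oxopentanoate | C=C(COCc1ccc2ccccc2c1)[C@H](CC=O)CC(=O)OC | intermediate
8 | 2-bromoprop-2-en-1-ol | C=C(Br)CO | starting material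
9 | [(2-bromoprop-2-en-1-yl)oxy](tert-butyl)diphenylsilane | C=C(Br)CO[Si](c1ccccc1)(c1ccccc1)C(C)(C)C | intermediate
10 | {3-[(tert-butyldiphenylsilyl)oxy]prop-1-en-2-yl}lithium | [Li]C(=C)CO[Si](c1ccccc1)(c1ccccc1)C(C)(C)C | intermediate
11 | lithium (5R)-2-{[(tert-butyldiphenylsilyl)oxy]methyl}-7-methoxy-5-[3-(naphthalen-2-ylmethoxy)prop-1-en-2-yl]-7-oxohept-1-en-3-olate (C3 epimers) | C=C(COCc1ccc2ccccc2c1)[C@H](CC([O-])C(=C)CO[Si](c1ccccc1)(c1ccccc1)C(C)(C)C)CC(=O)OC.[Li+] | intermediate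
12 | methyl (3R)-5-(acetyloxy)-6-{[(tert-butyldiphenylsilyl)oxy]methyl}-3-[3-(naphthalen-2-ylmethoxy)prop-1-en-2-yl]hept-6-enoate (C5 epimers) | C=C(COCc1ccc2ccccc2c1)[C@H](CC(OC(C)=O)C(=C)CO[Si](c1ccccc1)(c1ccccc1)C(C)(C)C)CC(=O)OC | intermediate
13 | bis(trimethylsilyl ketene acetal) of 12 (acetate and methyl ester both O-silylated) | C=C(COCc1ccc2ccccc2c1)[C@H](CC(OC(=C)O[Si](C)(C)C)C(=C)CO[Si](c1ccccc1)(c1ccccc1)C(C)(C)C)C=C(OC)O[Si](C)(C)C | intermediate
14 | trimethylsilyl ester of 15 that still carries the methyl trimethylsilyl ketene acetal | C=C(COCc1ccc2ccccc2c1)[C@H](C/C=C(\CO[Si](c1ccccc1)(c1ccccc1)C(C)(C)C)CCC(=O)O[Si](C)(C)C)C=C(OC)O[Si](C)(C)C | intermediate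
15 | (4Z,7R)-4-{[(tert-butyldiphenylsilyl)oxy]methyl}-9-methoxy-7-[3-(naphthalen-2-ylmethoxy)prop-1-en-2-yl]-9-oxonon-4-enoic acid | C=C(COCc1ccc2ccccc2c1)[C@H](C/C=C(\CO[Si](c1ccccc1)(c1ccccc1)C(C)(C)C)CCC(=O)O)CC(=O)OC | intermediate
16 | 1-(1,3-dioxoisoindolin-2-yl) 9-methyl (4Z,7R)-4-{[(tert-butyldiphenylsilyl)oxy]methyl}-7-[3-(naphthalen-2-ylmethoxy)prop-1-en-2-yl]non-4-enedioate | C=C(COCc1ccc2ccccc2c1)[C@H](C/C=C(\CO[Si](c1ccccc1)(c1ccccc1)C(C)(C)C)CCC(=O)ON1C(=O)c2ccccc2C1=O)CC(=O)OC | intermediate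
17 | methyl (3R,5Z)-8-(1,3,2-benzodioxaborol-2-yl)-6-{[(tert-butyldiphenylsilyl)oxy]methyl}-3-[3-(naphthalen-2-ylmethoxy)prop-1-en-2-yl]oct-5-enoate | C=C(COCc1ccc2ccccc2c1)[C@H](C/C=C(\CO[Si](c1ccccc1)(c1ccccc1)C(C)(C)C)CCB1Oc2ccccc2O1)CC(=O)OC | intermediate
18 | methyl (3R,5Z)-6-{[(tert-butyldiphenylsilyl)oxy]methyl}-3-[3-(naphthalen-2-ylmethoxy)prop-1-en-2-yl]-8-(4,4,5,5-tetramethyl-1,3,2-dioxaborolan-2-yl)oct-5-enoate | C=C(COCc1ccc2ccccc2c1)[C@H](C/C=C(\CO[Si](c1ccccc1)(c1ccccc1)C(C)(C)C)CCB1OC(C)(C)C(C)(C)O1)CC(=O)OC | intermediate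
19 | (3R,5Z)-6-{[(tert-butyldiphenylsilyl)oxy]methyl}-3-[3-(naphthalen-2-ylmethoxy)prop-1-en-2-yl]-8-(4,4,5,5-tetramethyl-1,3,2-dioxaborolan-2-yl)oct-5-enal | C=C(COCc1ccc2ccccc2c1)[C@H](C/C=C(\CO[Si](c1ccccc1)(c1ccccc1)C(C)(C)C)CCB1OC(C)(C)C(C)(C)O1)CC=O | intermediate
20 | methyl prop-2-ynoate | C#CC(=O)OC | starting material
21 | [(3-iodo-1-methoxypropa-1,2-dien-1-yl)oxy]trimethylsilane | IC=C=C(OC)O[Si](C)(C)C | intermediate
22 | O-trimethylsilyl ether of 23 | C=C(COCc1ccc2ccccc2c1)[C@H](C/C=C(\CO[Si](c1ccccc1)(c1ccccc1)C(C)(C)C)CCB1OC(C)(C)C(C)(C)O1)C[C@@H](O[Si](C)(C)C)/C(C(=O)OC)=C/I | intermediate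
23 | methyl (2Z,3R,5R,7Z)-8-{[(tert-butyldiphenylsilyl)oxy]methyl}-3-hydroxy-2-(iodomethylidene)-5-[3-(naphthalen-2-ylmethoxy)prop-1-en-2-yl]-10-(4,4,5,5-tetramethyl-1,3,2-dioxaborolan-2-yl)dec-7-enoate | C=C(COCc1ccc2ccccc2c1)[C@H](C/C=C(\CO[Si](c1ccccc1)(c1ccccc1)C(C)(C)C)CCB1OC(C)(C)C(C)(C)O1)C[C@@H](O)/C(C(=O)OC)=C/I | intermediate
24 | potassium trifluoroborate corresponding to 23 (BF3K in place of the pinacol boronate) | C=C(COCc1ccc2ccccc2c1)[C@H](C/C=C(\CO[Si](c1ccccc1)(c1ccccc1)C(C)(C)C)CC[B-](F)(F)F)C[C@@H](O)/C(C(=O)OC)=C/I.[K+] | intermediate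
25 | methyl (1Z,5Z,8R,10R)-5-{[(tert-butyldiphenylsilyl)oxy]methyl}-10-hydroxy-8-[3-(naphthalen-2-ylmethoxy)prop-1-en-2-yl]cyclodeca-1,5-diene-1-carboxylate (both ring olefins trans across the ring) | C=C(COCc1ccc2ccccc2c1)[C@H]1C[C@@H](O)/C(C(=O)OC)=C/CC/C(CO[Si](c2ccccc2)(c2ccccc2)C(C)(C)C)=C/C1 | intermediate
26 | (1R,2E,6Z,9R)-6-{[(tert-butyldiphenylsilyl)oxy]methyl}-2-(hydroxymethyl)-9-[3-(naphthalen-2-ylmethoxy)prop-1-en-2-yl]cyclodeca-2,6-dien-1-ol | C=C(COCc1ccc2ccccc2c1)[C@H]1C[C@@H](O)/C(CO)=C/CC/C(CO[Si](c2ccccc2)(c2ccccc2)C(C)(C)C)=C/C1 | intermediate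
27 | (4R)-4-benzyl-3-propanoyl-1,3-oxazolidin-2-one | CCC(=O)N1[C@H](Cc2ccccc2)COC1=O | starting material
28 | (Z)-dibutylboron enolate of 27 | C/C=C(\OB(CCCC)CCCC)N1[C@H](Cc2ccccc2)COC1=O | intermediate
29 | O-dibutylboryl aldolate of 30 | O=C([C@H](C)[C@H](C)OB(CCCC)CCCC)N1[C@H](Cc2ccccc2)COC1=O | intermediate
30 | (4R)-4-benzyl-3-[(2R,3S)-3-hydroxy-2-methylbutanoyl]-1,3-oxazolidin-2-one | O=C([C@H](C)[C@H](C)O)N1[C@H](Cc2ccccc2)COC1=O | intermediate
31 | (4R)-4-benzyl-3-[(2R,3S)-3-{[tert-butyl(dimethyl)silyl]oxy}-2-methylbutanoyl]-1,3-oxazolidin-2-one | O=C([C@H](C)[C@H](C)O[Si](C)(C)C(C)(C)C)N1[C@H](Cc2ccccc2)COC1=O | intermediate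
32 | lithium (2R,3S)-3-{[tert-butyl(dimethyl)silyl]oxy}-2-methylbutaneperoxoate | [Li+].[O-]OC(=O)[C@H](C)[C@H](C)O[Si](C)(C)C(C)(C)C | intermediate
33 | (2R,3S)-3-{[tert-butyl(dimethyl)silyl]oxy}-2-methylbutanoic acid | OC(=O)[C@H](C)[C@H](C)O[Si](C)(C)C(C)(C)C | intermediate
34 | [(1E,5Z,8R,10R)-5-{[(tert-butyldiphenylsilyl)oxy]methyl}-10-hydroxy-8-[3-(naphthalen-2-ylmethoxy)prop-1-en-2-yl]cyclodeca-1,5-dien-1-yl]methyl (2R,3S)-3-{[tert-butyl(dimethyl)silyl]oxy}-2-methylbutanoate | C=C(COCc1ccc2ccccc2c1)[C@H]1C[C@@H](O)/C(COC(=O)[C@H](C)[C@H](C)O[Si](C)(C)C(C)(C)C)=C/CC/C(CO[Si](c2ccccc2)(c2ccccc2)C(C)(C)C)=C/C1 | intermediate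
35 | 3-methylbut-2-enoic acid | CC(C)=CC(=O)O | starting material
36 | (1R,2E,6Z,9R)-2-({[(2R,3S)-3-{[tert-butyl(dimethyl)silyl]oxy}-2-methylbutanoyl]oxy}methyl)-6-{[(tert-butyldiphenylsilyl)oxy]methyl}-9-[3-(naphthalen-2-ylmethoxy)prop-1-en-2-yl]cyclodeca-2,6-dien-1-yl 3-methylbut-2-enoate | C=C(COCc1ccc2ccccc2c1)[C@H]1C[C@@H](OC(=O)C=C(C)C)/C(COC(=O)[C@H](C)[C@H](C)O[Si](C)(C)C(C)(C)C)=C/CC/C(CO[Si](c2ccccc2)(c2ccccc2)C(C)(C)C)=C/C1 | intermediate
37 | (1R,2E,6Z,9R)-2-({[(2R,3S)-3-{[tert-butyl(dimethyl)silyl]oxy}-2-methylbutanoyl]oxy}methyl)-6-{[(tert-butyldiphenylsilyl)oxy]methyl}-9-(3-hydroxyprop-1-en-2-yl)cyclodeca-2,6-dien-1-yl 3-methylbut-2-enoate | C=C(CO)[C@H]1C[C@@H](OC(=O)C=C(C)C)/C(COC(=O)[C@H](C)[C@H](C)O[Si](C)(C)C(C)(C)C)=C/CC/C(CO[Si](c2ccccc2)(c2ccccc2)C(C)(C)C)=C/C1 | intermediate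
38 | (1R,2E,6Z,9R)-9-[3-(acetyloxy)prop-1-en-2-yl]-2-({[(2R,3S)-3-{[tert-butyl(dimethyl)silyl]oxy}-2-methylbutanoyl]oxy}methyl)-6-{[(tert-butyldiphenylsilyl)oxy]methyl}cyclodeca-2,6-dien-1-yl 3-methylbut-2-enoate | C=C(COC(C)=O)[C@H]1C[C@@H](OC(=O)C=C(C)C)/C(COC(=O)[C@H](C)[C@H](C)O[Si](C)(C)C(C)(C)C)=C/CC/C(CO[Si](c2ccccc2)(c2ccccc2)C(C)(C)C)=C/C1 | intermediate
39 | (1R,2E,6Z,9R)-9-[3-(acetyloxy)prop-1-en-2-yl]-6-(hydroxymethyl)-2-({[(2R,3S)-3-hydroxy-2-methylbutanoyl]oxy}methyl)cyclodeca-2,6-dien-1-yl 3-methylbut-2-enoate | C=C(COC(C)=O)[C@H]1C[C@@H](OC(=O)C=C(C)C)/C(COC(=O)[C@H](C)[C@H](C)O)=C/CC/C(CO)=C/C1 | intermediate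
40 | CNP0227102.1, (1(10)E,4S,5R,7S,9R)-12-acetoxy-4,5-epoxy-15-hydroxy-14-{[(2R,3S)-3-hydroxy-2-methylbutanoyl]oxy}-9-[(3-methylbut-2-enoyl)oxy]germacra-1(10),11(13)-diene | C=C(COC(C)=O)[C@H]1C[C@@H](OC(=O)C=C(C)C)/C(COC(=O)[C@H](C)[C@H](C)O)=C/CC[C@@]2(CO)O[C@@H]2C1 | target

**Step count and risks**
Total: 22 steps. Longest linear sequence: 18 steps from (R)-carvone (steps 1–5, 7–14, 18–22); side branches are step 6 and steps 15–17.

Most likely to fail, step 13: slow transfer of the primary alkyl group from boron may let protodeboronation, β-hydride elimination from the alkylpalladium intermediate and intermolecular coupling (oligomers) outrun closure of the strained ten-membered 1,5-diene ring, and prolonged heating may start a Cope rearrangement. The fallback forms the same C1–C2 bond in a radical/nickel manifold. It sets out from boronate 18: oxidation (NaBO3·4H2O, THF/H2O) would give methyl (3R,5Z)-6-{[(tert-butyldiphenylsilyl)oxy]methyl}-8-hydroxy-3-[3-(naphthalen-2-ylmethoxy)prop-1-en-2-yl]oct-5-enoate F1, an Appel reaction (I2, PPh3, imidazole) the corresponding primary iodide F2, iBu2AlH at −78 °C the iodo aldehyde F3, and the iodo-aldol of step 12 the alkyl iodide/alkenyl iodide F4. A nickel-catalysed reductive cross-electrophile cyclization (NiI2, 4,4'-di-tert-butyl-2,2'-bipyridine, zinc dust, NaI, N,N-dimethylacetamide, high dilution), in which the alkenyl iodide enters by oxidative addition and the alkyl iodide as a radical, would then close the ring and come back to the route at macrocycle 25.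

Second, step 22: the tartrate-bound titanium alkoxide may have to attack a face of the ring olefin that the preferred ring conformer shields (poor facial selectivity), and the Lewis-acidic titanium may promote transannular opening of the new epoxide by the C1=C10 olefin. The fallback uses reagent control that needs no metal alkoxide and sets out from bis-silyl ether 38: Shi epoxidation (fructose-derived ketone or its enantiomer, chosen by the spiro transition-state model for the required face, potassium peroxymonosulfate KHSO5, K2CO3 buffer, MeCN/dimethoxymethane/H2O, 0 °C) should epoxidize only the electron-richest olefin C4=C5 and give the 15-O-tert-butyldiphenylsilyl 3'-O-tert-butyldimethylsilyl ether of the target F5, and buffered desilylation (Bu4NF, AcOH, THF) would come back to the route at target 40.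

Third, step 12: background addition promoted by Me3SiI alone and 1,3-induction from C7 may erode catalyst control at C9, and the strong Lewis acid may cleave ether protecting groups. The fallback separates bond formation from stereocontrol and sets out from aldehyde 19: a MgI2-mediated iodo-aldol with methyl propiolate (CH2Cl2, 0 °C) would give the (Z)-β-iodo adduct as a C3 epimer mixture F6, Dess–Martin oxidation the alkylidene β-keto ester F7, and Corey–Bakshi–Shibata reduction ((S)-2-methyl-CBS-oxazaborolidine, catecholborane, −78 °C, the alkenyl group acting as the large substituent) would come back to the route at the (3R)-alcohol 23.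

**Further compounds**
F1 | step 13 | methyl (3R,5Z)-6-{[(tert-butyldiphenylsilyl)oxy]methyl}-8-hydroxy-3-[3-(naphthalen-2-ylmethoxy)prop-1-en-2-yl]oct-5-enoate | C=C(COCc1ccc2ccccc2c1)[C@H](C/C=C(\CO[Si](c1ccccc1)(c1ccccc1)C(C)(C)C)CCO)CC(=O)OC
F2 | step 13 | methyl (3R,5Z)-6-{[(tert-butyldiphenylsilyl)oxy]methyl}-8-iodo-3-[3-(naphthalen-2-ylmethoxy)prop-1-en-2-yl]oct-5-enoate | C=C(COCc1ccc2ccccc2c1)[C@H](C/C=C(\CO[Si](c1ccccc1)(c1ccccc1)C(C)(C)C)CCI)CC(=O)OC
F3 | step 13 | (3R,5Z)-6-{[(tert-butyldiphenylsilyl)oxy]methyl}-8-iodo-3-[3-(naphthalen-2-ylmethoxy)prop-1-en-2-yl]oct-5-enal | C=C(COCc1ccc2ccccc2c1)[C@H](C/C=C(\CO[Si](c1ccccc1)(c1ccccc1)C(C)(C)C)CCI)CC=O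
F4 | step 13 | methyl (2Z,3R,5R,7Z)-8-{[(tert-butyldiphenylsilyl)oxy]methyl}-3-hydroxy-10-iodo-2-(iodomethylidene)-5-[3-(naphthalen-2-ylmethoxy)prop-1-en-2-yl]dec-7-enoate | C=C(COCc1ccc2ccccc2c1)[C@H](C/C=C(\CO[Si](c1ccccc1)(c1ccccc1)C(C)(C)C)CCI)C[C@@H](O)/C(C(=O)OC)=C/I
F5 | step 22 | 15-O-tert-butyldiphenylsilyl 3'-O-tert-butyldimethylsilyl ether of 40 | C=C(COC(C)=O)[C@H]1C[C@@H](OC(=O)C=C(C)C)/C(COC(=O)[C@H](C)[C@H](C)O[Si](C)(C)C(C)(C)C)=C/CC[C@@]2(CO[Si](c3ccccc3)(c3ccccc3)C(C)(C)C)O[C@@H]2C1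
F6 | step 12 | methyl (2Z,5R,7Z)-8-{[(tert-butyldiphenylsilyl)oxy]methyl}-3-hydroxy-2-(iodomethylidene)-5-[3-(naphthalen-2-ylmethoxy)prop-1-en-2-yl]-10-(4,4,5,5-tetramethyl-1,3,2-dioxaborolan-2-yl)dec-7-enoate (C3 epimers) | C=C(COCc1ccc2ccccc2c1)[C@H](C/C=C(\CO[Si](c1ccccc1)(c1ccccc1)C(C)(C)C)CCB1OC(C)(C)C(C)(C)O1)CC(O)/C(C(=O)OC)=C/I
F7 | step 12 | methyl (2Z,5R,7Z)-8-{[(tert-butyldiphenylsilyl)oxy]methyl}-2-(iodomethylidene)-5-[3-(naphthalen-2-ylmethoxy)prop-1-en-2-yl]-3-oxo-10-(4,4,5,5-tetramethyl-1,3,2-dioxaborolan-2-yl)dec-7-enoate | C=C(COCc1ccc2ccccc2c1)[C@H](C/C=C(\CO[Si](c1ccccc1)(c1ccccc1)C(C)(C)C)CCB1OC(C)(C)C(C)(C)O1)CC(=O)/C(C(=O)OC)=C/I
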